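## Structural features

The target is a trans-fused decalin of the eremophilane type. Ring A is C1–C5 plus C10, ring B is C5–C10, the two share the C5–C10 bond, and β denotes the face of the angular methyl (C14 on C5). Seven stereocentres form one unbroken chain C3–C4–C5–C10–C9–C8–C7: an equatorial 3α-acyloxy group beside the equatorial 4β-methyl (C15), the quaternary C5 with its axial methyl, the 10α-hydrogen, an equatorial 9α-acyloxy group, an axial free 8α-hydroxyl and an equatorial 7α-isopropenyl group. Both esters are (Z)-hex-2-enoates, which lose their geometry on carboxyl activation and can migrate from O9 to the cis-vicinal O8. The isopropenyl group is sensitive to acid and to hydrogenation. The real difficulty is threefold. Quaternary C5 must be made in the right absolute sense between two stereocentres. The carbinol carbons C3 and C9 both lie 1,3 to the axial C14 methyl, so hydride reagents approach from the α face and give the axial, wrong alcohols. Three secondary hydroxyls must be told apart at the end. The key step exploits the pattern of ring B: methyl on C5 and oxygen on C8 and C9 are the substituents of 2-methoxy-5-methyl-1,4-benzoquinone, and ring A with its single oxygen at C3 is a 2-silyloxydiene added across C5=C10.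

## Logic of the disconnections

24 ⇒ 23. The two cis C=C bonds of the ester chains are traced back to C≡C bonds. A (Z)-2-enoic acid isomerises when activated; an ynoate has no geometry to lose. The forward step must stop at the alkene and spare the C11=C12 alkene.

23 ⇒ 21 + 22. The two acyl C–O bonds at O3 and O9 are cut. This removes twelve carbons at once and leaves a triol. The forward step must acylate the two equatorial hydroxyls and leave the axial, doubly flanked O8–H free.

21 ⇒ 20. The C3–H bond is cut (carbinol to ketone). The 3α-alcohol is the equatorial, more stable epimer, but its formation by hydride needs attack on the β face, which C14 screens. The ketone is therefore kept until ring B holds no reducible group. The forward step must be an electron-transfer reduction under thermodynamic control that spares the alkene.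

20 ⇒ 19. No skeletal bond is cut: the C3 ketone is masked as a dioxolane and O8 and O9 as silyl ethers. All three must fall in one acidic operation mild enough for the isopropenyl group.

19 ⇒ 17 (through 18) ⇒ 16. The C11=C12 alkene is traced to the C11–O bond of a tertiary alcohol, and the O8 silyl ether to the free hydroxyl. The three-carbon unit can then come from acetone. The elimination must run toward a methyl group and not toward C7, and O8 must be blocked so that only the C11 hydroxyl can leave.

16 ⇒ 15. The C8–H bond is cut. The forward step needs hydride on the equatorial trajectory from the β face to give the axial 8α-alcohol.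

15 ⇒ 12 (through 13 and 14). The C7–C11 bond and the C6–H bond are cut. Conjugate hydride addition to the enone gives the C7–C8 enolate regiospecifically, which deprotonation of a ketone flanked by C7 and C9 could not guarantee. The forward step must form the C–C bond at C7 from the α face.

12 ⇒ 11 ⇒ 10. The C9–H bond (its configuration) and the O9–Si bond are addressed. Hydride reduction at C9 is expected to give the axial 9β-alcohol, but once C8 is a ketone C9 is its α-carbon and can be equilibrated to the equatorial epimer. Enolisation must be possible only toward C9, which holds because C5 is quaternary.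

10 ⇒ 8 (through 9). A 1,3-carbonyl transposition is undone: the C8 ketone and C6=C7 alkene come from the C6 ketone and the C7=C8 methyl enol ether, and the C9–H bond from the C9 ketone. Ring B is then a 2-methoxy-ene-dione, a quinone-derived ring; O6 served only to activate the dienophile and leaves as water. The forward step needs 1,2-reduction of both carbonyls and an acid step that spares the dioxolane.

8 ⇒ 7. The two C3–O bonds of the dioxolane are cut. The forward step must select the one saturated ketone. The mask is needed because every later hydride would reduce C3 to the axial alcohol.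

7 ⇒ 5 (through 6). The C4–H and C10–H bonds (configurations) and the O–Si bond are addressed. Both centres are α to carbonyl groups, so the trans fusion and the equatorial 4β-methyl are reached by equilibration from the kinetic adduct. The forward step relies on 7 being the most stable of the four diastereomers; C5 is quaternary and cannot be lost.

5 ⇒ 2 + 4. The C4–C5 and C1–C10 bonds are cut (retro-Diels–Alder). Two achiral components, each one step from a commercial compound, replace a bicyclic compound with a quaternary centre. The forward step needs site, regio- and facial selectivity. The silyl group of 4 is tert-butyldimethylsilyl, not trimethylsilyl: a trimethylsilyl enol ether is cleaved by traces of HCl from a titanium chloride catalyst and its adduct would not survive isolation.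

2 ⇒ 1 and 4 ⇒ 3. The C–OMe bond of 2 is cut (oxidative addition of methanol to 1), and the O–Si bond of 4 (silylation of the enol of 3 on its only enolisable side). The first needs regioselective addition, the second (Z) geometry.

## Other disconnections considered

Alternative 1: The cut is at C5–C10 and C6–C7. In the forward step the triene aldehyde A1 undergoes an intramolecular Diels–Alder reaction: its 2-substituted acrolein unit (C5=C6) adds to the tethered 2-silyloxydiene (C7=C8–C9=C10) and gives A2, closing both rings at once.
- In its favour: two rings, two C–C bonds and the quaternary centre arise in one step. The trans fusion forms directly, so no C10 epimerisation is needed. C3 and C4 are already in the tether and steer the facial course. C6 arrives as a methylene, so no oxygen has to be removed there. The C8 silyl enol ether of A2 is a handle for oxygenation at C9 (Rubottom type) and for the C7 aldol.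
- Against it here: A1 needs two acyclic stereocentres made beforehand by asymmetric aldol or crotylation chemistry. It holds an enal and a silyloxydiene in one molecule, so hetero-cycloaddition and oligomerisation compete. The angular carbon arrives as an aldehyde and must be deoxygenated at a neopentyl position. O9 is absent and must be added.
- Comparison: on rings formed per step and on the C10/C4 configuration this plan is the better one. Mechanistically the two are equal, both being thermal or Lewis-acid [4+2] additions of a silyloxydiene. On step economy the chosen plan is ahead: it reaches the bicyclic 5 in three steps and sets the absolute configuration with a catalyst, whereas A1 must be built linearly and the aldehyde reduced afterwards.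

Alternative 2: The cut is at C5–C6. In the forward step Fe(acac)3 and PhSiH3 transfer a hydrogen atom to the exocyclic methylene carbon (C14) of A3; the tertiary C5 radical adds to the terminal carbon (C6) of the vinyl ketone in a 6-endo Giese closure and gives A4.
- In its favour: the quaternary methyl is created from a plain methylene. A4 already carries the C8 ketone next to a correctly configured equatorial 9α-silyloxy group and the 3α-silyloxy group. No carbonyl transposition and no removal of O6 are needed. After A4 only aldol, reduction, dehydration, deprotection, acylation and semihydrogenation remain.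
- Against it here: the configuration of C5 is decided in a radical closure with an early transition state, where cis-fused product is a serious competitor. The α-silyloxy vinyl ketone is prone to reduction and polymerisation. A3 needs four stereocentres (C3, C4, C10, C9) on a cyclohexane, with absolute configuration from elsewhere.
- Comparison: on oxidation-state economy in ring B and on the length of the sequence after the key step this alternative is the better one. On control of the quaternary centre the chosen plan is better, because a chelated catalyst fixes C5 in a concerted step. Overall length is expected to be similar or longer because of the synthesis of A3.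

Alternative 3: The cut is at C7–C8. In the forward step ZnBr2 activates the C8 aldehyde of A5; C7 of the prenyl chain attacks it while a methyl hydrogen passes to oxygen (type 1 carbonyl-ene), which gives A6 with the C8 hydroxyl and the isopropenyl group formed together.
- In its favour: no dehydration and no regiochemical question at C11. O8 emerges free while O3 (silyl) and O9 (4-methoxybenzyl) carry different groups, so the three oxygens are differentiated from the start. The step is atom-economical.
- Against it here: the required product has the 8α-hydroxyl axial and cis to the isopropenyl group, whereas zinc-promoted ene closures of this kind normally give the all-equatorial arrangement; the outcome rests on chelation between the aldehyde and the C9 ether oxygen. The α-alkoxy aldehyde can epimerise at C9. Prins-type capture by bromide can intervene. The hardest element, quaternary C5 with its neighbours C4 and C10, is left to the synthesis of A5.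
- Comparison: on the end-game (protecting-group logic, isopropenyl installation) this alternative is the better one. On the central problem of C5 and on early step economy the chosen plan is better. Mechanistically the ene closure is a substrate-controlled pericyclic step, the chosen key step a catalyst-controlled one.

Key step: step 3

Remark: the BINOL antipode that exposes the quinone face leading to the 5β-methyl series is assigned by a test reaction.

## Route

Step 1
Reactants: 1 2-methyl-1,4-benzoquinone
Product: 2 2-methoxy-5-methyl-1,4-benzoquinone
Conditions: MeOH, ZnCl2, 25 → 65 °C (2 equiv of 1; the second equivalent is the oxidant)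
Reagents that add atoms: methanol, CO
Why: ZnCl2-promoted conjugate addition of methanol to the ring carbon para to the methyl-bearing carbon gives the methoxyhydroquinone, which a second molecule of 1 re-oxidises (oxidative nucleophilic addition to a quinone); this is a known preparation of 2.

Step 2
Reactants: 3 pent-1-en-3-one
Product: 4 (Z)-3-(tert-butyldimethylsilyloxy)penta-1,3-diene
Conditions: t-BuMe2SiOTf, Et3N, Et2O, 0 °C
Reagents that add atoms: tert-butyldimethylsilyl trifluoromethanesulfonate, CC(C)(C)[Si](C)(C)OS(=O)(=O)C(F)(F)F
Why: Soft enolisation and O-silylation of the ketone on its only enolisable (ethyl) side; the (Z)-enol ether is favoured because it keeps the methyl group away from the vinyl group.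

Step 3
Reactants: 2 2-methoxy-5-methyl-1,4-benzoquinone; 4 (Z)-3-(tert-butyldimethylsilyloxy)penta-1,3-diene
Product: 5 cis-fused endo adduct 3-(tert-butyldimethylsilyloxy)-8-methoxy-4α,5β-dimethyl-10βH-decal-2,7-diene-6,9-dione (eremophilane numbering)
Conditions: BINOL (the antipode that gives 5), TiCl2(O-i-Pr)2 (10 mol % each, giving (BINOL)TiCl2), 4 Å molecular sieves, CH2Cl2, −30 °C
Reagents that add atoms: none
Why: This is a concerted, asynchronous endo [4+2] cycloaddition of an electron-rich 2-silyloxydiene to a Lewis-acid-activated quinone, with the C4–C5 bond more advanced because the enol ether β-carbon C4 attacks C5, the β-position of the chelated C9 carbonyl. The closest known reaction type is the cycloaddition of 2-methoxy-5-methylbenzoquinone at its methyl-bearing double bond under chelating tin or titanium chlorides, which is also known with BINOL-derived titanium dichloride catalysts. Ring A is the only ring closed; it closes in the cycloaddition itself by suprafacial addition of diene carbons C1–C4 across C5=C10 and leaves the C2=C3 silyl enol ether. Site selectivity comes from the methoxy group, which makes C7=C8 an electron-rich vinylogous ester and leaves C5=C10 as the only dienophile. Regioselectivity comes from five-membered chelation of titanium by O9 and the methoxy oxygen, which activates the C9 carbonyl and not the more basic C6 carbonyl, so C5 becomes the electrophilic terminus and pairs with C4, the nucleophilic terminus fixed by the silyloxy group. C5 (methyl β) is set by the BINOL ligand, which shields one face of the chelated quinone; it is the only stereocentre of 5 that is kept. C10 (cis fusion) follows from suprafacial addition and C4 (methyl trans to C14) from the endo transition state with the (Z)-methyl outside; both are corrected in step 4.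

Step 4
Reactants: 5 cis-fused endo adduct
Product: 7 trans-fused 8-methoxy-4β,5β-dimethyl-10αH-decal-7-ene-3,6,9-trione, via cis-fused 4α-methyl trione 6 (not isolated)
Conditions: 1 M HCl, THF, 0 °C; then NaOMe (0.2 equiv), MeOH, 25 °C
Reagents that add atoms: none
Why: Acid hydrolysis of the silyl enol ether protonates C2 and leaves C4 untouched; methoxide then epimerises C10 (α to the C9 carbonyl) and C4 (α to the C3 carbonyl) by enolate equilibration. The trans-decalin with equatorial 4β-methyl cis to the axial 5β-methyl is expected to be the most stable isomer, as in friedelin-type 4,5-dimethyl-3-ketones, and the sp2 carbons C3, C7 and C9 remove most 1,3-diaxial contacts of C14. C5 is quaternary, so neither aromatisation nor loss of this centre is possible.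

Step 5
Reactants: 7 trans-fused trione
Product: 8 3,3-ethylenedioxy-8-methoxy-4β,5β-dimethyl-10αH-decal-7-ene-6,9-dione
Conditions: Me3SiOCH2CH2OSiMe3, Me3SiOTf (cat.), CH2Cl2, −78 → −20 °C
Reagents that add atoms: 1,2-bis(trimethylsilyloxy)ethane, C[Si](C)(C)OCCO[Si](C)(C)C
Why: Silyl-triflate-catalysed acetalisation under kinetic control selects the only saturated ketone; C6 is a vinylogous ester carbonyl and C9 a conjugated α-oxygenated enone carbonyl, both far less electrophilic.

Step 6
Reactants: 8 dioxolane ene-dione
Product: 10 3,3-ethylenedioxy-9β-hydroxy-4β,5β-dimethyl-10αH-decal-6-en-8-one, via 6β,9β-diol 9 (not isolated)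
Conditions: LiAlH4, THF, −78 → 0 °C; then 0.5 M HCl, THF, 0 °C
Reagents that add atoms: water, O
Why: Hydride reduces both ring B carbonyls 1,2; dilute acid then hydrolyses the 6-hydroxy enol ether to the C8 ketone with loss of water across C6–C7 (Stork–Danheiser-type reductive carbonyl transposition, known for 2-methoxy-ene-diones of this kind), the dioxolane hydrolysing much more slowly than the enol ether. Hydride is expected to reach C9 from the α face, anti to C14, so the 9β-alcohol is drawn; C6 is lost in the same step and C9 is corrected in step 8.

Step 7
Reactants: 10 9β-hydroxy enone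
Product: 11 9β-(tert-butyldimethylsilyloxy)-3,3-ethylenedioxy-4β,5β-dimethyl-10αH-decal-6-en-8-one
Conditions: t-BuMe2SiOTf, 2,6-lutidine, CH2Cl2, −78 → 0 °C
Reagents that add atoms: tert-butyldimethylsilyl trifluoromethanesulfonate, CC(C)(C)[Si](C)(C)OS(=O)(=O)C(F)(F)F
Why: O-silylation of a hindered secondary alcohol with a silyl triflate and a hindered pyridine base, which does not enolise the ketone at low temperature.

Step 8
Reactants: 11 9β-silyloxy enone
Product: 12 9α-(tert-butyldimethylsilyloxy)-3,3-ethylenedioxy-4β,5β-dimethyl-10αH-decal-6-en-8-one
Conditions: DBU, toluene, 80 °C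
Reagents that add atoms: none
Why: Base-mediated α-epimerisation; C9 is the only enolisable position of this enone (the γ-carbon C5 is quaternary), and the equatorial 9α-silyl ether is favoured because the axial epimer is 1,3-diaxial to the C14 methyl.

Step 9
Reactants: 12 9α-silyloxy enone
Product: 15 9α-(tert-butyldimethylsilyloxy)-3,3-ethylenedioxy-11-hydroxy-4β,5β-dimethyl-7βH,10αH-eremophilan-8-one, via lithium enolate 13 (not isolated), via chlorozinc enolate 14 (not isolated)
Conditions: Li(s-Bu)3BH, THF, −78 °C; ZnCl2; acetone, −78 → −40 °C; aq. NH4Cl
Reagents that add atoms: acetone, CC(C)=O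
Why: Conjugate hydride addition at C6 gives the C7–C8 enolate regiospecifically, and after exchange to zinc (less basic, so acetone is not enolised) it adds to acetone (reductive aldol); the zinc-mediated acetone aldol is the standard way to attach C11–C13 in eremophilanes. The electrophile enters C7 from the α face, anti to the axial C14 methyl, as in C2 alkylation of 3-keto steroid enolates, which places the hydroxyisopropyl group equatorial; this is also the thermodynamic outcome of the reversible aldol.

Step 10
Reactants: 15 β-hydroxy ketone
Product: 16 9α-(tert-butyldimethylsilyloxy)-3,3-ethylenedioxy-4β,5β-dimethyl-7βH,10αH-eremophilane-8α,11-diol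
Conditions: Li(s-Bu)3BH (3 equiv), THF, −78 °C; then H2O
Reagents that add atoms: none
Why: Substrate-controlled ketone reduction; the bulky trialkylborohydride takes the equatorial trajectory from the β face because the axial α approach is blocked by the axial hydrogens on C6 and C10, which gives the axial 8α-alcohol as with 2,6-diequatorially substituted cyclohexanones.

Step 11
Reactants: 16 8α,11-diol
Product: 17 9α-(tert-butyldimethylsilyloxy)-3,3-ethylenedioxy-8α-(triethylsilyloxy)-4β,5β-dimethyl-7βH,10αH-eremophilan-11-ol
Conditions: Et3SiCl, imidazole, DMAP (cat.), DMF, 0 → 25 °C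
Reagents that add atoms: chlorotriethylsilane, CC[Si](Cl)(CC)CC
Why: Chlorosilane and imidazole silylate the secondary hydroxyl while the tertiary carbinol is inert; O8 is masked so that only the C11 hydroxyl can leave in the next step.

Step 12
Reactants: 17 tertiary alcohol
Product: 19 9α-(tert-butyldimethylsilyloxy)-3,3-ethylenedioxy-8α-(triethylsilyloxy)-4β,5β-dimethyl-7βH,10αH-eremophil-11-ene, via tertiary chlorosulfite 18 (not isolated)
Conditions: SOCl2, pyridine, CH2Cl2, −40 → 0 °C
Reagents that add atoms: none
Why: Pyridine-mediated E2 elimination of the tertiary chlorosulfite; the only ring hydrogen available, H7β, is axial, 1,3-diaxial to the C14 methyl and flanked by the C8 silyl ether, so the base removes a methyl hydrogen and the isopropenyl alkene forms.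

Step 13
Reactants: 19 protected isopropenyl compound
Product: 20 8α,9α-dihydroxy-4β,5β-dimethyl-7βH,10αH-eremophil-11-en-3-one
Conditions: 48 % aq. HF, MeCN, 0 → 25 °C
Reagents that add atoms: water, O
Why: Aqueous HF cleaves both silyl ethers and, as a dilute aqueous acid, hydrolyses the dioxolane in the same operation (global deprotection); at this acidity the 1,1-disubstituted alkene is protonated far more slowly than the acetal.

Step 14
Reactants: 20 keto diol
Product: 21 4β,5β-dimethyl-7βH,10αH-eremophil-11-ene-3α,8α,9α-triol
Conditions: Li, NH3 (l), THF, EtOH, −78 °C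
Reagents that add atoms: none
Why: Dissolving-metal reduction proceeds through the ketyl and the carbanion and gives the more stable equatorial 3α-alcohol, trans to the 4β-methyl, as known for friedelin-type 3-ketones. A hydride would attack from the α face and give the axial 3β-alcohol because the β approach is 1,3-diaxial to C14. The isolated alkene is not reduced.

Step 15
Reactants: 21 triol; 22 hex-2-ynoic acid (2.3 equiv)
Product: 23 3α,9α-bis(hex-2-ynoyloxy)-4β,5β-dimethyl-7βH,10αH-eremophil-11-en-8α-ol
Conditions: i-PrN=C=N-i-Pr, DMAP (cat.), CH2Cl2, −20 → 0 °C
Reagents that add atoms: none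
Why: Steglich esterification of the two equatorial hydroxyls; the axial 8α-hydroxyl, flanked by the isopropenyl group and the new C9 ester, is the slowest to acylate, in line with the equatorial-over-axial preference of cis-diols and polyhydroxy steroids.

Step 16
Reactants: 23 bis-ynoate
Product: 24 3α,9α-bis[(Z)-hex-2-enoyloxy]-4β,5β-dimethyl-7βH,10αH-eremophil-11-en-8α-ol (CNP0420276.1)
Conditions: H2 (1 atm), Pd/CaCO3 poisoned with Pb(OAc)2, quinoline, EtOAc, 25 °C
Reagents that add atoms: none
Why: Semihydrogenation on lead-poisoned palladium adds one equivalent of hydrogen syn to each ynoate and gives both (Z)-enoates; the 1,1-disubstituted C11=C12 alkene reacts much more slowly on this catalyst.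

## Compound list

1 | 2-methyl-1,4-benzoquinone | CC1=CC(=O)C=CC1=O | starting material
2 | 2-methoxy-5-methyl-1,4-benzoquinone | COC1=CC(=O)C(C)=CC1=O | intermediate
3 | pent-1-en-3-one | CCC(=O)C=C | starting material
4 | (Z)-3-(tert-butyldimethylsilyloxy)penta-1,3-diene | C/C=C(/C=C)O[Si](C)(C)C(C)(C)C | intermediate
5 | cis-fused endo adduct, 3-silyl enol ether, 4α-Me, 5β-Me, 10β-H | COC1=CC(=O)[C@]2(C)[C@H](C)C(O[Si](C)(C)C(C)(C)C)=CC[C@@H]2C1=O | intermediate
6 | cis-fused 8-methoxy-4α,5β-dimethyl-10βH-decal-7-ene-3,6,9-trione | COC1=CC(=O)[C@]2(C)[C@H](C)C(=O)CC[C@@H]2C1=O | intermediate (not isolated)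
7 | trans-fused 8-methoxy-4β,5β-dimethyl-10αH-decal-7-ene-3,6,9-trione | COC1=CC(=O)[C@]2(C)[C@@H](C)C(=O)CC[C@H]2C1=O | intermediate
8 | 3,3-ethylenedioxy-8-methoxy-4β,5β-dimethyl-10αH-decal-7-ene-6,9-dione | COC1=CC(=O)[C@]2(C)[C@@H](C)C3(OCCO3)CC[C@H]2C1=O | intermediate
9 | 3,3-ethylenedioxy-8-methoxy-4β,5β-dimethyl-10αH-decal-7-ene-6β,9β-diol (expected epimers; C6 is lost, C9 is corrected later) | COC1=C[C@@H](O)[C@]2(C)[C@@H](C)C3(OCCO3)CC[C@H]2[C@H]1O | intermediate (not isolated)
10 | 3,3-ethylenedioxy-9β-hydroxy-4β,5β-dimethyl-10αH-decal-6-en-8-one | O=C1C=C[C@]2(C)[C@@H](C)C3(OCCO3)CC[C@H]2[C@H]1O | intermediate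
11 | 9β-(tert-butyldimethylsilyloxy)-3,3-ethylenedioxy-4β,5β-dimethyl-10αH-decal-6-en-8-one | O=C1C=C[C@]2(C)[C@@H](C)C3(OCCO3)CC[C@H]2[C@H]1O[Si](C)(C)C(C)(C)C | intermediate
12 | 9α-(tert-butyldimethylsilyloxy)-3,3-ethylenedioxy-4β,5β-dimethyl-10αH-decal-6-en-8-one | O=C1C=C[C@]2(C)[C@@H](C)C3(OCCO3)CC[C@H]2[C@@H]1O[Si](C)(C)C(C)(C)C | intermediate
13 | lithium C7–C8 enolate of the 9α-silyloxy 8-ketone | [Li]OC1=CC[C@]2(C)[C@@H](C)C3(OCCO3)CC[C@H]2[C@@H]1O[Si](C)(C)C(C)(C)C | intermediate (not isolated)
14 | chlorozinc C7–C8 enolate of the 9α-silyloxy 8-ketone | Cl[Zn]OC1=CC[C@]2(C)[C@@H](C)C3(OCCO3)CC[C@H]2[C@@H]1O[Si](C)(C)C(C)(C)C | intermediate (not isolated)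
15 | 9α-(tert-butyldimethylsilyloxy)-3,3-ethylenedioxy-11-hydroxy-7βH,10αH-eremophilan-8-one (4β,5β-dimethyl) | CC(C)(O)[C@@H]1C[C@]2(C)[C@@H](C)C3(OCCO3)CC[C@H]2[C@H](O[Si](C)(C)C(C)(C)C)C1=O | intermediate
16 | 9α-(tert-butyldimethylsilyloxy)-3,3-ethylenedioxy-7βH,10αH-eremophilane-8α,11-diol | CC(C)(O)[C@@H]1C[C@]2(C)[C@@H](C)C3(OCCO3)CC[C@H]2[C@H](O[Si](C)(C)C(C)(C)C)[C@@H]1O | intermediate
17 | 9α-(tert-butyldimethylsilyloxy)-3,3-ethylenedioxy-8α-(triethylsilyloxy)-7βH,10αH-eremophilan-11-ol | CC(C)(O)[C@@H]1C[C@]2(C)[C@@H](C)C3(OCCO3)CC[C@H]2[C@H](O[Si](C)(C)C(C)(C)C)[C@@H]1O[Si](CC)(CC)CC | intermediate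
18 | 11-O-chlorosulfite of 17 (sulfur configuration undefined) | ClS(=O)OC(C)(C)[C@@H]1C[C@]2(C)[C@@H](C)C3(OCCO3)CC[C@H]2[C@H](O[Si](C)(C)C(C)(C)C)[C@@H]1O[Si](CC)(CC)CC | intermediate (not isolated)
19 | 9α-(tert-butyldimethylsilyloxy)-3,3-ethylenedioxy-8α-(triethylsilyloxy)-7βH,10αH-eremophil-11-ene | C=C(C)[C@@H]1C[C@]2(C)[C@@H](C)C3(OCCO3)CC[C@H]2[C@H](O[Si](C)(C)C(C)(C)C)[C@@H]1O[Si](CC)(CC)CC | intermediate
20 | 8α,9α-dihydroxy-7βH,10αH-eremophil-11-en-3-one | C=C(C)[C@@H]1C[C@]2(C)[C@@H](C)C(=O)CC[C@H]2[C@H](O)[C@@H]1O | intermediate
21 | 7βH,10αH-eremophil-11-ene-3α,8α,9α-triol | C=C(C)[C@@H]1C[C@]2(C)[C@@H](C)[C@H](O)CC[C@H]2[C@H](O)[C@@H]1O | intermediate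
22 | hex-2-ynoic acid | CCCC#CC(=O)O | starting material
23 | 3α,9α-bis(hex-2-ynoyloxy)-7βH,10αH-eremophil-11-en-8α-ol | C=C(C)[C@@H]1C[C@]2(C)[C@@H](C)[C@H](OC(=O)C#CCCC)CC[C@H]2[C@H](OC(=O)C#CCCC)[C@@H]1O | intermediate
24 | 3α,9α-bis[(Z)-hex-2-enoyloxy]-7βH,10αH-eremophil-11-en-8α-ol (CNP0420276.1) | C=C(C)[C@@H]1C[C@]2(C)[C@@H](C)[C@H](OC(=O)/C=C\CCC)CC[C@H]2[C@H](OC(=O)/C=C\CCC)[C@@H]1O | target

## Step count and least certain steps

Total: 16 steps. Longest linear sequence: 15 steps (from 1 through steps 1 and 3–16). Step 2 is a one-step branch, and 22 enters in step 15.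

Step 3 (key step). The ligand may discriminate the two quinone faces too weakly for this silyloxydiene, or the catalyst may desilylate the diene and give stepwise conjugate addition that erodes selectivity. The fallback replaces asymmetric catalysis by resolution and sets out from 2 and 4. Achiral chelating SnCl4 (CH2Cl2, −78 °C) keeps the site and regiochemistry and gives 5 together with its mirror image, the enantiomeric adduct F1. The conditions of step 4 convert the pair, through 6 and the enantiomeric cis-fused trione F2, into 7 and the enantiomeric trans-fused trione F3. Preparative chromatography on a chiral stationary phase removes F3, and the route is rejoined at 7.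

Step 4. Enolisation toward the hindered C4 may be slow, the four-isomer equilibrium may not lie far enough on the side of 7, or the ene-dione may suffer under methoxide. The fallback separates the two equilibrations and sets out from 5. DBU (CH2Cl2, 25 °C) epimerises C10 alone while ring A is still an enol ether and gives the trans-fused silyl enol ether F4. Dilute HCl in THF then gives the trans-fused 4α-methyl trione F5. The one remaining centre, C4, is equilibrated under acid catalysis (p-TsOH, CHCl3, 40 °C), which enolises toward the more substituted carbon and generates no enolate of the ene-dione. The route is rejoined at 7.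

Step 9. Hydride may add 1,2 and not 1,4, because the β-carbon C6 is neopentyl, or boron residues may interfere with the aldol. The fallback sets out from 12. RhCl(PPh3)3-catalysed 1,4-hydrosilylation with Et3SiH gives the triethylsilyl enol ether F6. MeLi (THF, 0 °C) releases the boron-free lithium enolate 13, which is taken through 14 with ZnCl2 and acetone as before. The route is rejoined at 15.

Step 12. Elimination may run toward C7 and give the tetrasubstituted alkene, or the tertiary chlorosulfite may ionise and give chloride or rearranged products. The fallback fixes the alkene position by construction and sets out from 12. The reductive aldol of step 9 is run with 1-(trimethylsilyl)propan-2-one in place of acetone and gives the β-hydroxysilane F7 (either C11 epimer). Li(s-Bu)3BH as in step 10 gives the β-hydroxysilane diol F8. KH in THF triggers a Peterson elimination of the tertiary alkoxide, which can only form the C11=C12 bond, and gives the 8α-hydroxy isopropenyl compound F9; O8 needs no protection, and any silyl shift from O9 to O8 is without consequence. Aqueous HF in MeCN as in step 13 removes the remaining groups, and the route is rejoined at 20.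

Step 15. The axial O8–H may be acylated as well, or the acyl group may migrate from O9 to O8. The fallback changes the basis of selectivity and sets out from 21. Bu2SnO (toluene, reflux, removal of water) gives the 8,9-O-dibutylstannylene acetal F10, in which the equatorial O9 is the activated oxygen. Hex-2-ynoyl chloride F11, made from 22 with (COCl)2 and catalytic DMF, with Et3N (CH2Cl2, 0 °C) acylates O9 through the tin acetal and the free O3 directly; aqueous work-up frees O8. The route is rejoined at 23.

## Further compounds

F1 | step 3 | enantiomer of adduct 5 | COC1=CC(=O)[C@@]2(C)[C@@H](C)C(O[Si](C)(C)C(C)(C)C)=CC[C@H]2C1=O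
F2 | step 3 | enantiomer of cis-fused trione 6 (not isolated) | COC1=CC(=O)[C@@]2(C)[C@@H](C)C(=O)CC[C@H]2C1=O
F3 | step 3 | enantiomer of trans-fused trione 7 | COC1=CC(=O)[C@@]2(C)[C@H](C)C(=O)CC[C@@H]2C1=O
F4 | step 4 | trans-fused 3-(tert-butyldimethylsilyloxy)-8-methoxy-4α,5β-dimethyl-10αH-decal-2,7-diene-6,9-dione | COC1=CC(=O)[C@]2(C)[C@H](C)C(O[Si](C)(C)C(C)(C)C)=CC[C@H]2C1=O
F5 | step 4 | trans-fused 8-methoxy-4α,5β-dimethyl-10αH-decal-7-ene-3,6,9-trione | COC1=CC(=O)[C@]2(C)[C@H](C)C(=O)CC[C@H]2C1=O
F6 | step 9 | 9α-(tert-butyldimethylsilyloxy)-3,3-ethylenedioxy-8-(triethylsilyloxy)-4β,5β-dimethyl-10αH-decal-7-ene | CC[Si](CC)(CC)OC1=CC[C@]2(C)[C@@H](C)C3(OCCO3)CC[C@H]2[C@@H]1O[Si](C)(C)C(C)(C)C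
F7 | step 12 | 9α-(tert-butyldimethylsilyloxy)-3,3-ethylenedioxy-11-hydroxy-12-(trimethylsilyl)-7βH,10αH-eremophilan-8-one (C11 undefined) | C[Si](C)(C)CC(C)(O)[C@@H]1C[C@]2(C)[C@@H](C)C3(OCCO3)CC[C@H]2[C@H](O[Si](C)(C)C(C)(C)C)C1=O
F8 | step 12 | 9α-(tert-butyldimethylsilyloxy)-3,3-ethylenedioxy-12-(trimethylsilyl)-7βH,10αH-eremophilane-8α,11-diol (C11 undefined) | C[Si](C)(C)CC(C)(O)[C@@H]1C[C@]2(C)[C@@H](C)C3(OCCO3)CC[C@H]2[C@H](O[Si](C)(C)C(C)(C)C)[C@@H]1O
F9 | step 12 | 9α-(tert-butyldimethylsilyloxy)-3,3-ethylenedioxy-7βH,10αH-eremophil-11-en-8α-ol | C=C(C)[C@@H]1C[C@]2(C)[C@@H](C)C3(OCCO3)CC[C@H]2[C@H](O[Si](C)(C)C(C)(C)C)[C@@H]1O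
F10 | step 15 | 8α,9α-O-(dibutylstannylene) acetal of triol 21 | C=C(C)[C@@H]1C[C@]2(C)[C@@H](C)[C@H](O)CC[C@H]2[C@@H]3O[Sn](CCCC)(CCCC)O[C@H]13
F11 | step 15 | hex-2-ynoyl chloride | CCCC#CC(=O)Cl
A1 | alternative 1 | (7E)-4,9-bis(tert-butyldimethylsilyloxy)-3-methyl-2-methylidenedeca-7,9-dienal (eremophilane C4 and C3 configured as in the target) | C=C(C=O)[C@@H](C)[C@H](O[Si](C)(C)C(C)(C)C)CC/C=C/C(=C)O[Si](C)(C)C(C)(C)C
A2 | alternative 1 | trans-fused 5-formyl-3α,8-bis(tert-butyldimethylsilyloxy)-4β-methyl-10αH-decal-8-ene | C1C[C@]2(C=O)[C@@H](C)[C@H](O[Si](C)(C)C(C)(C)C)CC[C@H]2C=C1O[Si](C)(C)C(C)(C)C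
A3 | alternative 2 | 1-(tert-butyldimethylsilyloxy)-1-[4-(tert-butyldimethylsilyloxy)-3-methyl-2-methylidenecyclohexyl]but-3-en-2-one | C=C1[C@@H](C)[C@H](O[Si](C)(C)C(C)(C)C)CC[C@H]1[C@H](O[Si](C)(C)C(C)(C)C)C(=O)C=C
A4 | alternative 2 | trans-fused 3α,9α-bis(tert-butyldimethylsilyloxy)-4β,5β-dimethyl-10αH-decalin-8-one | C1C[C@]2(C)[C@@H](C)[C@H](O[Si](C)(C)C(C)(C)C)CC[C@H]2[C@H](O[Si](C)(C)C(C)(C)C)C1=O
A5 | alternative 3 | 2-[4-(tert-butyldimethylsilyloxy)-2,3-dimethyl-2-(3-methylbut-2-en-1-yl)cyclohexyl]-2-(4-methoxybenzyloxy)acetaldehyde | CC(C)=CC[C@]1(C)[C@@H](C)[C@H](O[Si](C)(C)C(C)(C)C)CC[C@H]1[C@H](OCc2ccc(OC)cc2)C=O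
A6 | alternative 3 | 3α-(tert-butyldimethylsilyloxy)-9α-(4-methoxybenzyloxy)-7βH,10αH-eremophil-11-en-8α-ol | C=C(C)[C@@H]1C[C@]2(C)[C@@H](C)[C@H](O[Si](C)(C)C(C)(C)C)CC[C@H]2[C@H](OCc3ccc(OC)cc3)[C@@H]1O
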